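**Plan**

- Retrosynthetic cuts: C6–C7 (Suzuki–Miyaura coupling at an enol triflate); then the C8–C9 bond is opened and C7–C9 restored, which re-expands the cyclopentenone to a six-membered α,β-epoxy ketone; then the oxirane oxygen, the C10–Cl bond and the acetyl group are removed, the C12–O bond goes back to a phenol, and C13–C14 is cut to a benzylic bromide and hept-1-yne.
- Enabling feature: C12 is tied to the C9 carbonyl twice, through C11=C10 and through C8, and C8 carries the one-carbon branch C7. Writing C7 between C8 and C9 turns ring C8–C12 into a six-membered 4-acetoxy-dienone (an oxidised para-alkylphenol) whose C7–C8 oxirane lies α,β to C9.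
- Forward order: the alkyne chain is joined to the arene; the phenol is dearomatised to the para-quinol (the carbocycle is the former arene ring); the oxirane ring is added to one enone; acetylation, C10 chlorination and semi-hydrogenation follow; the six-membered ring contracts to the cyclopentenone (step 10); the C1–C6 chain is joined last.
- Stereochemistry: C12 comes from the catalyst-controlled, hydroxyl-syn mono-epoxidation that desymmetrises the achiral quinol (step 6) and is a bystander afterwards. 14Z comes from Lindlar hydrogenation, 7E from the enol triflate geometry (retained in the coupling), and 5E from syn-hydroboration.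

Key step: step 10

Assumption: the absolute sense of induction of the amine catalyst in step 6 cannot be predicted for a cross-conjugated quinol. The route is written for whichever of the two pseudo-enantiomeric cinchona amines leads to 9.

**Route**

Step 1
Reactants: 1 4-hydroxybenzyl alcohol
Product: 2 [4-(tert-butyldimethylsilyloxy)phenyl]methanol
Conditions: NaH (1.0 equiv), THF, 0 °C; TBSCl (1.05 equiv), 0 to 25 °C
Reagents that add atoms: tert-butyldimethylsilyl chloride, CC(C)(C)[Si](C)(C)Cl
Why: One equivalent of NaH should deprotonate only the phenol, which is far more acidic than the benzylic alcohol, and the phenoxide is silylated at oxygen (chemoselective O-silylation).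

Step 2
Reactants: 2 [4-(tert-butyldimethylsilyloxy)phenyl]methanol
Product: 3 [4-(bromomethyl)phenoxy](tert-butyl)dimethylsilane
Conditions: CBr4, PPh3, CH2Cl2, 0 °C
Reagents that add atoms: carbon tetrabromide, BrC(Br)(Br)Br
Why: The Appel reaction converts the primary benzylic alcohol into the bromide under neutral conditions that should leave the aryl silyl ether intact.

Step 3
Reactants: 4 hept-1-yne; 3 [4-(bromomethyl)phenoxy](tert-butyl)dimethylsilane
Product: 6 tert-butyldimethyl[4-(oct-2-yn-1-yl)phenoxy]silane, via hept-1-ynylmagnesium bromide 5 (not isolated)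
Conditions: 4, EtMgBr, THF, 40 °C; then CuBr·SMe2 (5 mol %), 3, 50 °C
Reagents that add atoms: none
Why: Copper-catalysed coupling of an alkynyl Grignard reagent with a benzylic bromide forms C13–C14 by direct substitution, and because the alkyne is the nucleophile no propargyl/allenyl ambiguity can arise.

Step 4
Reactants: 6 tert-butyldimethyl[4-(oct-2-yn-1-yl)phenoxy]silane
Product: 7 4-(oct-2-yn-1-yl)phenol
Conditions: TBAF (1.1 equiv), THF, 0 °C; aq. NH4Cl
Reagents that add atoms: none
Why: Fluoride cleaves the aryl silyl ether through the strong Si–F bond (desilylation), and the skipped alkyne should not isomerise at this temperature.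

Step 5
Reactants: 7 4-(oct-2-yn-1-yl)phenol
Product: 8 4-hydroxy-4-(oct-2-yn-1-yl)cyclohexa-2,5-dien-1-one
Conditions: PhI(OAc)2 (1.1 equiv), MeCN–H2O (3:1), 0 °C
Reagents that add atoms: water, O
Why: Oxidative dearomatisation with a trivalent iodine reagent: ligand exchange at iodine and two-electron oxidation make the ring electrophilic, and water should add at the alkyl-bearing para carbon to give the achiral para-quinol.

Step 6
Reactants: 8 4-hydroxy-4-(oct-2-yn-1-yl)cyclohexa-2,5-dien-1-one
Product: 9 (4R,5S,6R)-5,6-epoxy-4-hydroxy-4-(oct-2-yn-1-yl)cyclohex-2-en-1-one (oxirane syn to the hydroxyl)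
Conditions: 9-amino(9-deoxy)epi-quinidine or 9-amino(9-deoxy)epi-quinine (10 mol %; both to be tried, and the one giving 9 used), CF3CO2H (20 mol %), 50 % aq. H2O2 (1.2 equiv), 1,4-dioxane, 30 °C
Reagents that add atoms: hydrogen peroxide, OO
Why: Proposed new method: the closest known reaction is the Weitz–Scheffer epoxidation of cyclic enones (4,4-disubstituted cyclohex-2-enones included) with aqueous H2O2 under catalysis by cinchona-derived primary amine salts, not yet applied to a cross-conjugated 4-hydroxycyclohexadienone; here the amine should condense with the C9 carbonyl to an iminium ion, its protonated quinuclidine should hand H2O2 to one β-carbon on a face fixed relative to the catalyst, and the enamine should then close the oxirane; because turning the quinol by 180° under the bound catalyst exchanges arm and face together, the catalyst allows only syn attack on one arm or anti attack on the other, and the hydroxyl (hydrogen bond to the peroxide, smaller than the propargylic CH2) should select the syn path, so that C12, C8 and C7 are set together and a lapse in substrate control would give the separable anti diastereomer and not the antipode.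

Step 7
Reactants: 9 (4R,5S,6R)-5,6-epoxy-4-hydroxy-4-(oct-2-yn-1-yl)cyclohex-2-en-1-one
Product: 10 (4R,5S,6R)-4-acetoxy-5,6-epoxy-4-(oct-2-yn-1-yl)cyclohex-2-en-1-one
Conditions: Ac2O, Et3N, DMAP (cat.), CH2Cl2, 0 to 25 °C
Reagents that add atoms: acetic anhydride, CC(=O)OC(C)=O
Why: DMAP-catalysed acylation should esterify the tertiary alcohol without touching a stereocentre, since the syn oxirane offers the neighbouring oxygen no backside path.

Step 8
Reactants: 10 (4R,5S,6R)-4-acetoxy-5,6-epoxy-4-(oct-2-yn-1-yl)cyclohex-2-en-1-one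
Product: 11 (4R,5S,6R)-4-acetoxy-2-chloro-5,6-epoxy-4-(oct-2-yn-1-yl)cyclohex-2-en-1-one
Conditions: PhICl2 (1.2 equiv), pyridine, CH2Cl2, 0 to 25 °C, dark
Reagents that add atoms: (dichloroiodo)benzene, ClI(Cl)c1ccccc1
Why: α-Chlorination of an enone with (dichloroiodo)benzene and pyridine: chlorine adds across C10=C11, the only C=C left, and pyridine-induced loss of HCl keeps the chlorine on C10; the internal alkyne is far less reactive towards electrophilic chlorine than the Z-alkene would be, which is why the chain is carried as an alkyne to this point.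

Step 9
Reactants: 11 (4R,5S,6R)-4-acetoxy-2-chloro-5,6-epoxy-4-(oct-2-yn-1-yl)cyclohex-2-en-1-one
Product: 12 (4R,5S,6R)-4-acetoxy-2-chloro-5,6-epoxy-4-[(2Z)-oct-2-en-1-yl]cyclohex-2-en-1-one
Conditions: H2 (1 atm), Pd/CaCO3 poisoned with Pb(OAc)2 (Lindlar catalyst), quinoline, EtOAc, 20 °C
Reagents that add atoms: none
Why: Lindlar semi-hydrogenation delivers one equivalent of hydrogen syn on the poisoned palladium surface to give the 14Z alkene, while the hindered, electron-poor chloroenone and the oxirane should not compete.

Step 10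
Reactants: 12 (4R,5S,6R)-4-acetoxy-2-chloro-5,6-epoxy-4-[(2Z)-oct-2-en-1-yl]cyclohex-2-en-1-one
Product: 14 (4R,5Z)-4-acetoxy-2-chloro-5-(hydroxymethylidene)-4-[(2Z)-oct-2-en-1-yl]cyclopent-2-en-1-one, via the 5-formyl keto tautomer 13 (not isolated)
Conditions: BF3·OEt2 (0.3 equiv), CH2Cl2, −40 to 0 °C; aq. NaHCO3
Reagents that add atoms: none
Why: BF3 binds the oxirane oxygen, the C8–O bond lengthens (C8 is β to the C9 carbonyl, whereas a cation at C7 would sit α to it), and the C7–C9 acyl bond shifts to C8 on the face opposite the departing oxygen, leaving C7 as a formyl carbon (13) that enolises to the hydrogen-bonded hydroxymethylene ketone 14. The closest known reaction type is the Lewis-acid rearrangement of 2,3-epoxycyclohexanones to 2-formylcyclopentanones (α,β-epoxy ketone to β-dicarbonyl by 1,2-acyl shift). Ring C8–C12 is not closed by a cyclisation; it arises by ring contraction, C8–C9 forming as C7–C9 breaks and C7 leaving the ring. The transient centre C8 of 13 (inversion at the migration terminus) is erased on enolisation, and C12, fixed in step 6, keeps all four of its bonds. Three diversions have to lose: a 1,2-hydride shift from C7 (to the 1,2-dione enol), a semipinacol shift of C11 or C13 away from C12, and trapping of C8 by the ester; an acyl group is the better migrating group in epoxy ketones, the acetate (unlike a free hydroxyl or a silyl ether) gives no push for a C12 substituent, and sitting on the same face as the oxirane oxygen it has no backside trajectory to C8.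

Step 11
Reactants: 14 (4R,5Z)-4-acetoxy-2-chloro-5-(hydroxymethylidene)-4-[(2Z)-oct-2-en-1-yl]cyclopent-2-en-1-one
Product: 15 (4R,5E)-4-acetoxy-2-chloro-4-[(2Z)-oct-2-en-1-yl]-5-{[(trifluoromethylsulfonyl)oxy]methylidene}cyclopent-2-en-1-one
Conditions: DBU (1.1 equiv), Tf2O (1.05 equiv), CH2Cl2, −78 °C
Reagents that add atoms: trifluoromethanesulfonic anhydride, O=S(=O)(OS(=O)(=O)C(F)(F)F)C(F)(F)F
Why: Enol triflate formation from a β-keto aldehyde under non-chelating conditions: with no metal to hold its two oxygens together the amidinium enolate should adopt the extended form and be sulfonylated at the less hindered aldehyde-derived oxygen anti to the C9 carbonyl, which gives the E-triflate.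

Step 12
Reactants: 16 methyl hex-5-ynoate
Product: 17 methyl (5E)-6-(4,4,5,5-tetramethyl-1,3,2-dioxaborolan-2-yl)hex-5-enoate
Conditions: pinacolborane (1.1 equiv), Cy2BH (5 mol %), neat, 25 °C
Reagents that add atoms: pinacolborane, [H]B1OC(C)(C)C(C)(C)O1
Why: Cy2BH-catalysed hydroboration of a terminal alkyne with pinacolborane adds H–B syn and anti-Markovnikov, which gives the E-alkenylboronate and leaves the ester alone.

Step 13
Reactants: 15 (4R,5E)-4-acetoxy-2-chloro-4-[(2Z)-oct-2-en-1-yl]-5-{[(trifluoromethylsulfonyl)oxy]methylidene}cyclopent-2-en-1-one; 17 methyl (5E)-6-(4,4,5,5-tetramethyl-1,3,2-dioxaborolan-2-yl)hex-5-enoate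
Product: 18 methyl (5E,7E,12R,14Z)-12-acetoxy-10-chloro-9-oxoprosta-5,7,10,14-tetraenoate
Conditions: Pd(PPh3)4 (5 mol %), K3PO4, THF–H2O (10:1), 25 °C
Reagents that add atoms: none
Why: Suzuki–Miyaura coupling: zerovalent palladium should insert into the activated C7–O(triflate) bond much faster than into the C10–Cl bond or the hindered tertiary allylic acetate, and transmetalation and reductive elimination join C6 to C7 with retention of the 5E and 7E geometries.

**Compound list**

1 | 4-hydroxybenzyl alcohol | OCc1ccc(O)cc1 | starting material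
2 | [4-(tert-butyldimethylsilyloxy)phenyl]methanol | CC(C)(C)[Si](C)(C)Oc1ccc(CO)cc1 | intermediate
3 | [4-(bromomethyl)phenoxy](tert-butyl)dimethylsilane | CC(C)(C)[Si](C)(C)Oc1ccc(CBr)cc1 | intermediate
4 | hept-1-yne | CCCCCC#C | starting material
5 | hept-1-ynylmagnesium bromide | CCCCCC#C[Mg]Br | intermediate
6 | tert-butyldimethyl[4-(oct-2-yn-1-yl)phenoxy]silane | CCCCCC#CCc1ccc(O[Si](C)(C)C(C)(C)C)cc1 | intermediate
7 | 4-(oct-2-yn-1-yl)phenol | CCCCCC#CCc1ccc(O)cc1 | intermediate
8 | 4-hydroxy-4-(oct-2-yn-1-yl)cyclohexa-2,5-dien-1-one | CCCCCC#CCC1(O)C=CC(=O)C=C1 | intermediate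
9 | (4R,5S,6R)-5,6-epoxy-4-hydroxy-4-(oct-2-yn-1-yl)cyclohex-2-en-1-one | CCCCCC#CC[C@@]1(O)C=CC(=O)[C@@H]2O[C@@H]21 | intermediate
10 | (4R,5S,6R)-4-acetoxy-5,6-epoxy-4-(oct-2-yn-1-yl)cyclohex-2-en-1-one | CCCCCC#CC[C@@]1(OC(C)=O)C=CC(=O)[C@@H]2O[C@@H]21 | intermediate
11 | (4R,5S,6R)-4-acetoxy-2-chloro-5,6-epoxy-4-(oct-2-yn-1-yl)cyclohex-2-en-1-one | CCCCCC#CC[C@@]1(OC(C)=O)C=C(Cl)C(=O)[C@@H]2O[C@@H]21 | intermediate
12 | (4R,5S,6R)-4-acetoxy-2-chloro-5,6-epoxy-4-[(2Z)-oct-2-en-1-yl]cyclohex-2-en-1-one | CCCCC/C=C\C[C@@]1(OC(C)=O)C=C(Cl)C(=O)[C@@H]2O[C@@H]21 | intermediate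
13 | (4S,5S)-4-acetoxy-2-chloro-5-formyl-4-[(2Z)-oct-2-en-1-yl]cyclopent-2-en-1-one (formyl cis to acetoxy) | CCCCC/C=C\C[C@@]1(OC(C)=O)C=C(Cl)C(=O)[C@@H]1C=O | intermediate
14 | (4R,5Z)-4-acetoxy-2-chloro-5-(hydroxymethylidene)-4-[(2Z)-oct-2-en-1-yl]cyclopent-2-en-1-one | CCCCC/C=C\C[C@@]1(OC(C)=O)C=C(Cl)C(=O)/C1=C\O | intermediate
15 | (4R,5E)-4-acetoxy-2-chloro-4-[(2Z)-oct-2-en-1-yl]-5-{[(trifluoromethylsulfonyl)oxy]methylidene}cyclopent-2-en-1-one | CCCCC/C=C\C[C@@]1(OC(C)=O)C=C(Cl)C(=O)/C1=C/OS(=O)(=O)C(F)(F)F | intermediate
16 | methyl hex-5-ynoate | C#CCCCC(=O)OC | starting material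
17 | methyl (5E)-6-(4,4,5,5-tetramethyl-1,3,2-dioxaborolan-2-yl)hex-5-enoate | COC(=O)CCC/C=C/B1OC(C)(C)C(C)(C)O1 | intermediate
18 | methyl (5E,7E,12R,14Z)-12-acetoxy-10-chloro-9-oxoprosta-5,7,10,14-tetraenoate | CCCCC/C=C\C[C@@]1(OC(C)=O)C=C(Cl)C(=O)/C1=C/C=C/CCCC(=O)OC | target

**Step count and risks**

Total step count: 13. Longest linear sequence: 12 steps (1 to 18 through steps 1–11 and 13).

Steps most likely to fail:

1. Step 6 (Proposed new method). The amine catalyst may discriminate poorly between the two enantiotopic enone arms (low enantiomeric purity), attack may occur anti to the hydroxyl, or a second epoxidation may follow. The fallback uses known chemistry, sets out from 8 and comes back at 10. Hydroxyl-directed Weitz–Scheffer epoxidation of 8 with tBuOOH and benzyltrimethylammonium hydroxide should give the racemic syn-epoxy quinol F1. Ac2O/DMAP should give its racemic acetate F2, and Luche reduction (NaBH4, CeCl3·7H2O, MeOH, −78 °C) the racemic allylic alcohol F3. Acylation with vinyl acetate and Burkholderia cepacia lipase then resolves F3 kinetically into the unreacted alcohol of the needed series F4 and the diacetate of the antipode F5. This is written for that sense of enzyme preference; in the opposite case the diacetate carries the needed series and is deacetylated at the secondary ester by the same lipase in buffer. Dess–Martin periodinane returns F4 to 10.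

2. Step 10. Ionisation at C8 may be slowed by the neighbouring acetoxy-bearing carbon, so that hydride shift from C7, front-side capture of C8 by the ester carbonyl or plain decomposition overtakes the acyl shift. The fallback gives up the ring contraction for the aldol construction of the C7=C8 bond that is established for 5-alkylidene-4-hydroxycyclopent-2-enones. No intermediate of the route can be carried over: it sets out from commercial (R)-4-(tert-butyldimethylsilyloxy)cyclopent-2-en-1-one and 1-bromooct-2-yne (the one-carbon homologue of 4) instead of a numbered compound, and comes back at 18.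
   - Barbier propargylation with zinc in THF (allenylzinc, SE2′) should add the oct-2-ynyl group to the carbonyl anti to the silyloxy group, giving the tertiary alcohol F6.
   - TBAF should give the cis-diol F7, and MnO2 should oxidise only the secondary allylic alcohol to the transposed hydroxy enone F8, whose former carbonyl carbon is now C12.
   - PhICl2/pyridine should chlorinate C10 to give F9, and Lindlar hydrogenation should give the Z-alkene F10.
   - The dianion of F10 (LiN(iPr)2, 2.2 equiv, THF, −78 °C) is added to methyl (5E)-7-oxohept-5-enoate F11 (Wittig product of methyl 5-oxopentanoate and Ph3P=CHCHO) to give the aldol F12.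
   - Ac2O/DMAP acetylates both hydroxyls to the diacetate F13, which should lose acetic acid from C7/C8 by E1cB elimination to give 18.

3. Step 11. Geometric control may be lost in the sulfonylation: the chelated, hydrogen-bonded enol may be triflated instead of the extended enolate, leading to the Z-triflate. The fallback sets out from 14 and comes back at 18; it moves control of the C7=C8 geometry from the kinetic triflation to a thermodynamic equilibration at the end. The Z-triflate F14 (also available on purpose with Tf2O, Et3N and LiOTf) is coupled with 17 as in step 13 to the (5E,7Z)-dienone F15. The C7=C8 bond is then equilibrated with catalytic I2 under visible light in CH2Cl2. The 7E isomer 18 is expected to be favoured because C6 then avoids the in-plane carbonyl oxygen and the dienone can stay planar.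

Further compounds
F1 | step 6 | racemic (4R*,5S*,6R*)-5,6-epoxy-4-hydroxy-4-(oct-2-yn-1-yl)cyclohex-2-en-1-one (racemate of 9, relative configuration shown) | CCCCCC#CC[C@@]1(O)C=CC(=O)[C@@H]2O[C@@H]21
F2 | step 6 | racemic (4R*,5S*,6R*)-4-acetoxy-5,6-epoxy-4-(oct-2-yn-1-yl)cyclohex-2-en-1-one (racemate of 10, relative configuration shown) | CCCCCC#CC[C@@]1(OC(C)=O)C=CC(=O)[C@@H]2O[C@@H]21
F3 | step 6 | racemic 4-acetoxy-5,6-epoxy-4-(oct-2-yn-1-yl)cyclohex-2-en-1-ol, hydroxyl cis to the oxirane (relative configuration shown) | CCCCCC#CC[C@@]1(OC(C)=O)C=C[C@H](O)[C@@H]2O[C@@H]21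
F4 | step 6 | 4-acetoxy-5,6-epoxy-4-(oct-2-yn-1-yl)cyclohex-2-en-1-ol, single enantiomer with the ring configuration of 10 | CCCCCC#CC[C@@]1(OC(C)=O)C=C[C@H](O)[C@@H]2O[C@@H]21
F5 | step 6 | 1,4-diacetoxy-5,6-epoxy-4-(oct-2-yn-1-yl)cyclohex-2-ene, antipodal series | CCCCCC#CC[C@]1(OC(C)=O)C=C[C@@H](OC(C)=O)[C@H]2O[C@H]21
F6 | step 10 | (1S,4R)-4-(tert-butyldimethylsilyloxy)-1-(oct-2-yn-1-yl)cyclopent-2-en-1-ol | CCCCCC#CC[C@@]1(O)C=C[C@H](O[Si](C)(C)C(C)(C)C)C1
F7 | step 10 | (1S,4R)-1-(oct-2-yn-1-yl)cyclopent-2-ene-1,4-diol | CCCCCC#CC[C@@]1(O)C=C[C@H](O)C1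
F8 | step 10 | (S)-4-hydroxy-4-(oct-2-yn-1-yl)cyclopent-2-en-1-one | CCCCCC#CC[C@@]1(O)C=CC(=O)C1
F9 | step 10 | (S)-2-chloro-4-hydroxy-4-(oct-2-yn-1-yl)cyclopent-2-en-1-one | CCCCCC#CC[C@@]1(O)C=C(Cl)C(=O)C1
F10 | step 10 | (S)-2-chloro-4-hydroxy-4-[(2Z)-oct-2-en-1-yl]cyclopent-2-en-1-one | CCCCC/C=C\C[C@@]1(O)C=C(Cl)C(=O)C1
F11 | step 10 | methyl (5E)-7-oxohept-5-enoate | COC(=O)CCC/C=C/C=O
F12 | step 10 | methyl (5E,14Z)-10-chloro-7,12-dihydroxy-9-oxoprosta-5,10,14-trienoate, C12 as in 18, mixture at C7 and C8 | CCCCC/C=C\C[C@@]1(O)C=C(Cl)C(=O)C1C(O)/C=C/CCCC(=O)OC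
F13 | step 10 | methyl (5E,14Z)-7,12-diacetoxy-10-chloro-9-oxoprosta-5,10,14-trienoate, C12 as in 18, mixture at C7 and C8 | CCCCC/C=C\C[C@@]1(OC(C)=O)C=C(Cl)C(=O)C1C(OC(C)=O)/C=C/CCCC(=O)OC
F14 | step 11 | (4R,5Z)-4-acetoxy-2-chloro-4-[(2Z)-oct-2-en-1-yl]-5-{[(trifluoromethylsulfonyl)oxy]methylidene}cyclopent-2-en-1-one | CCCCC/C=C\C[C@@]1(OC(C)=O)C=C(Cl)C(=O)/C1=C\OS(=O)(=O)C(F)(F)F
F15 | step 11 | methyl (5E,7Z,12R,14Z)-12-acetoxy-10-chloro-9-oxoprosta-5,7,10,14-tetraenoate | CCCCC/C=C\C[C@@]1(OC(C)=O)C=C(Cl)C(=O)/C1=C\C=C\CCCC(=O)OC
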